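**Retrosynthetic overview**
1. Ring A is numbered C1 (prenyl), C2-H, C3-H, C4 (OH), C5 (CHO), C6 (aroyl). The plan rests on the unbroken chain ketone carbon–C6–C5–formyl carbon, which is the C5–C4–C3–C2 skeleton of a 5-aryl-2(5H)-furanone. With that chain in place, only the bond between the two unsubstituted carbons C2 and C3 of ring A has to be made.
2. 33 ⇒ MOM keto aldehyde 32 ⇒ diol 30 ⇒ 7-hydroxy-3-arylphthalide 28 ⇒ (aromatisation) cyclohexadiene 26 ⇒ (6π-electrocyclisation, C2–C3) 3,4-dialkenylbutenolide 25.
3. 25 ⇒ Stille coupling at butenolide C3 (stannane 24) and Suzuki coupling at C4 (boronate 22) on dibromobutenolide 17 ⇒ mucobromic acid 12 + aryl Grignard reagent from bromide 11.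
4. 11 ⇒ 6-exo opening of the Sharpless epoxide of prenol 6 by the phenol next to bromine. The two catechol oxygens are told apart by formylation, allylation and Baeyer–Villiger oxidation of 2-bromo-4-methylphenol 1.
5. Order of rings: ring B (bought), dioxane ring (step 6), butenolide (step 7), ring A (step 12, aromatic after step 14). The lactone ring is opened again in step 16.

Key step: step 12

Assumption: Ar stands for (3R)-3-(2-hydroxypropan-2-yl)-7-methyl-2,3-dihydro-1,4-benzodioxin-5-yl; its tertiary alcohol is carried unprotected, and the carbon that ends as the ketone is carried as a mixture of epimers from 17 to 30.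

Step 1
Reactants: 1 2-bromo-4-methylphenol
Product: 2 3-bromo-2-hydroxy-5-methylbenzaldehyde
Conditions: MgCl2, Et3N, (CH2O)n, MeCN, reflux; 1 M HCl
Reagents that add atoms: formaldehyde (as paraformaldehyde), C=O
Why: Casnati–Skattebøl ortho-formylation, in which the phenoxide ArOMgCl directs formaldehyde to the only free ortho carbon (the para position carries the methyl group) and a second formaldehyde takes up hydride from the benzylic alkoxide to give the salicylaldehyde directly.

Step 2
Reactants: 2 3-bromo-2-hydroxy-5-methylbenzaldehyde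
Product: 3 3-bromo-5-methyl-2-(prop-2-enyloxy)benzaldehyde
Conditions: allyl bromide, K2CO3, DMF, rt
Reagents that add atoms: allyl bromide, C=CCBr
Why: Williamson etherification caps the oxygen next to bromine with a group that survives peracid and carbonate and comes off later under neutral conditions, so the two future catechol oxygens stay distinguishable.

Step 3
Reactants: 3 3-bromo-5-methyl-2-(prop-2-enyloxy)benzaldehyde
Product: 5 3-bromo-5-methyl-2-(prop-2-enyloxy)phenol, via aryl formate 4 (not isolated)
Conditions: mCPBA, CH2Cl2, rt; aq NaHCO3 wash; then K2CO3 (10 mol%), MeOH, rt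
Reagents that add atoms: mCPBA, O=C(OO)c1cccc(Cl)c1
Why: Baeyer–Villiger (Dakin-type) oxidation, in which the electron-rich ortho-alkoxyaryl group migrates in preference to hydrogen and the monosubstituted allyl alkene reacts far more slowly with the peracid, followed by transesterification of the formate.

Step 4
Reactants: 6 prenol (3-methylbut-2-en-1-ol)
Product: 8 [(2S)-3,3-dimethyloxiran-2-yl]methyl 4-methylbenzenesulfonate, via epoxy alcohol 7 (not isolated)
Conditions: Ti(OiPr)4 (5 mol%), L-(+)-DIPT (6 mol%), TBHP, 4 Å MS, CH2Cl2, −20 °C; P(OMe)3; then TsCl, Et3N, DMAP (5 mol%), −10 °C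
Reagents that add atoms: tert-butyl hydroperoxide, CC(C)(C)OO; 4-toluenesulfonyl chloride, Cc1ccc(cc1)S(=O)(=O)Cl
Why: Sharpless asymmetric epoxidation, in which the catalyst formed from Ti(OiPr)4 and L-(+)-DIPT delivers oxygen to the alkene face that makes the CH carbon (S), as with other 3,3-disubstituted allylic alcohols, and sulfonylation in the same flask avoids isolating the volatile, water-soluble epoxy alcohol.

Step 5
Reactants: 5 3-bromo-5-methyl-2-(prop-2-enyloxy)phenol; 8 [(2S)-3,3-dimethyloxiran-2-yl]methyl 4-methylbenzenesulfonate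
Product: 9 (2S)-2-{[3-bromo-5-methyl-2-(prop-2-enyloxy)phenoxy]methyl}-3,3-dimethyloxirane
Conditions: K2CO3, DMF, 50 °C
Reagents that add atoms: none
Why: SN2 displacement (Williamson) at the primary sulfonate carbon leaves the (S) centre untouched, because the other epoxide carbon is fully substituted and so closes off the epoxide-opening and re-closure path that erodes the ee of simple glycidyl sulfonates.

Step 6
Reactants: 9 (2S)-2-{[3-bromo-5-methyl-2-(prop-2-enyloxy)phenoxy]methyl}-3,3-dimethyloxirane
Product: 11 2-[(2R)-8-bromo-6-methyl-2,3-dihydro-1,4-benzodioxin-2-yl]propan-2-ol (Ar–Br), via epoxy phenol 10 (not isolated)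
Conditions: Pd(PPh3)4 (2 mol%), morpholine, THF, rt; then K2CO3, MeOH, rt to 40 °C
Reagents that add atoms: none
Why: Tsuji–Trost deallylation with zerovalent palladium frees the phenol beside bromine, and its phenoxide then opens the epoxide by 6-exo-tet SN2 attack at the secondary carbon with inversion, (S) to (R), since basic conditions disfavour 7-endo attack at the tertiary carbon.

Step 7
Reactants: 11 Ar–Br; 12 mucobromic acid
Product: 17 3,4-dibromo-5-Ar-furan-2(5H)-one (both C5 epimers), via aryllithium 13 (not isolated), via arylmagnesium bromide 14 (not isolated), via sodium mucobromate 15 (not isolated), via hydroxy acid 16 (not isolated)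
Conditions: 11, n-BuLi (2.1 equiv), THF, −78 °C; MgBr2·OEt2 (2.2 equiv), −78 to −40 °C; add to 15 [12 (1.3 equiv), NaH (1.3 equiv), THF, 0 °C] at −78 °C, to −20 °C; 2 M HCl, rt
Reagents that add atoms: none
Why: Bromine–lithium exchange and transmetalation give an aryl Grignard reagent that adds 1,2 to the open-chain aldehyde form of the pseudo-acid salt, the same reaction type as aryl Grignard additions to 3-hydroxyphthalides and Barbier allylations of mucohalic acids, after which the (Z)-hydroxy acid lactonises on acidification and the new C5 centre forms without control, which is harmless because it ends as the ketone carbon.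

Step 8
Reactants: 18 2,3-dibromoprop-1-ene; 19 2-methylprop-1-enylmagnesium bromide
Product: 20 2-bromo-5-methylhexa-1,4-diene
Conditions: CuI (5 mol%), THF, −10 °C to rt
Reagents that add atoms: none
Why: Copper-catalysed allylic substitution by a Grignard reagent, in which the vinylic bromide is inert and the SN2 and SN2' modes lead to the same product.

Step 9
Reactants: 20 2-bromo-5-methylhexa-1,4-diene
Product: 22 4,4,5,5-tetramethyl-2-(5-methylhexa-1,4-dien-2-yl)-1,3,2-dioxaborolane, via alkenyllithium 21 (not isolated)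
Conditions: t-BuLi (2.0 equiv), Et2O, −78 °C; i-PrOBpin, −78 °C to rt; 1 M HCl
Reagents that add atoms: 2-isopropoxy-4,4,5,5-tetramethyl-1,3,2-dioxaborolane, CC(C)OB1OC(C)(C)C(C)(C)O1
Why: Bromine–lithium exchange at −78 °C is much faster than deprotonation of the doubly allylic CH2, and the alkenyllithium is trapped at once by electrophilic borylation.

Step 10
Reactants: 17 3,4-dibromo-5-Ar-furan-2(5H)-one; 22 alkenyl pinacol boronate
Product: 23 3-bromo-4-(5-methylhexa-1,4-dien-2-yl)-5-Ar-furan-2(5H)-one
Conditions: 22 (1.05 equiv), PdCl2(dppf) (5 mol%), K3PO4, degassed THF/H2O 9:1, 40 °C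
Reagents that add atoms: none
Why: Suzuki–Miyaura coupling that is site-selective for C4, because the β-bromide of a 3,4-dihalobutenolide is a vinylogous acyl bromide and adds oxidatively to zerovalent palladium faster than the α-bromide, with the boronate kept near one equivalent to prevent double coupling.

Step 11
Reactants: 23 3-bromo-4-(5-methylhexa-1,4-dien-2-yl)-5-Ar-furan-2(5H)-one; 24 tributyl(1-ethoxyethenyl)stannane
Product: 25 3-(1-ethoxyethenyl)-4-(5-methylhexa-1,4-dien-2-yl)-5-Ar-furan-2(5H)-one
Conditions: Pd2(dba)3 (2.5 mol%), AsPh3 (20 mol%), CuI (10 mol%), NMP, 50 °C; Et3N-deactivated SiO2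
Reagents that add atoms: none
Why: Stille coupling of the remaining α-bromide under neutral, copper-assisted conditions, the usual second coupling on 4-substituted 3-bromobutenolides, run cool enough that the acid-sensitive triene can be isolated on amine-deactivated silica.

Step 12
Reactants: 25 3-(1-ethoxyethenyl)-4-(5-methylhexa-1,4-dien-2-yl)-5-Ar-furan-2(5H)-one
Product: 26 7-ethoxy-4-(3-methylbut-2-enyl)-3-Ar-5,6-dihydro-2-benzofuran-1(3H)-one
Conditions: degassed PhMe (0.01 M), BHT (10 mol%), base-washed sealed tube, 120–140 °C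
Reagents that add atoms: none
Why: On heating, the hexatriene CH2=C(OEt)–C3=C4–C(CH2CH=CMe2)=CH2, whose central double bond is the butenolide C3=C4 bond, undergoes a concerted, thermally allowed disrotatory 6π-electrocyclisation in which the two terminal methylene carbons bond to each other (the C2–C3 bond of ring A) and the remaining π-bonds move to the two positions exocyclic to the lactone. The closest known reaction type is the thermal closure of hexatrienes held on vicinally dialkenylated five-membered rings (furanones, maleimides, thiophenes, indoles), which is routinely followed by aromatisation. Ring A is the only ring closed, and it closes as an all-carbon six-membered ring by pericyclic union of two sp2 CH2 termini from the s-cis,s-cis conformer, which is accessible because the ring double bond fixes the arms cis and neither terminus carries an inward substituent. No stereocentre is formed, since both new sp3 carbons are CH2 groups and the sense of disrotation leaves no trace, while the (R) centre of the dioxane ring is remote and the lactone CH remains an epimer mixture. The step needs periselectivity for the triene over the prenyl alkene, over hydrogen shifts and over bimolecular Diels–Alder reactions: the prenyl C=C is insulated by a CH2 group and tethered too closely for an intramolecular cycloaddition, the lactone CH and the ethoxyvinyl arm lie trans across C3=C4 so that a 1,5-hydrogen shift is geometrically barred, and high dilution, BHT and acid-free glass suppress dimerisation, radical polymerisation and enol ether loss. Should the cyclohexadiene isomerise further by 1,5-hydrogen shifts, the isomers keep the same oxidation level and converge in steps 13 and 14.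

Step 13
Reactants: 26 7-ethoxy-4-(3-methylbut-2-enyl)-3-Ar-5,6-dihydro-2-benzofuran-1(3H)-one
Product: 27 7-hydroxy-4-(3-methylbut-2-enyl)-3-Ar-5,6-dihydro-2-benzofuran-1(3H)-one (β-keto lactone drawn as its enol)
Conditions: 1 M aq HCl, THF, rt
Reagents that add atoms: water, O
Why: Acid-catalysed hydrolysis of a β-alkoxyacrylate-type dienol ether (C-protonation, addition of water, loss of ethanol) removes the ethyl group before aromatisation, so that no aryl ethyl ether ever has to be cleaved, under conditions too mild to ionise the β-oxygenated tertiary alcohol or to hydrate the prenyl alkene.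

Step 14
Reactants: 27 7-hydroxy-4-(3-methylbut-2-enyl)-3-Ar-5,6-dihydro-2-benzofuran-1(3H)-one
Product: 28 7-hydroxy-4-(3-methylbut-2-enyl)-3-Ar-2-benzofuran-1(3H)-one
Conditions: DDQ (1.05 equiv), PhMe, 0 °C to rt
Reagents that add atoms: none
Why: DDQ dehydrogenation by hydride abstraction from a ring CH2 of a dihydrophenol tautomer is driven by aromatisation and is therefore much faster than attack at the prenyl or aryl methyl positions when one equivalent is used.

Step 15
Reactants: 28 7-hydroxy-4-(3-methylbut-2-enyl)-3-Ar-2-benzofuran-1(3H)-one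
Product: 29 7-(methoxymethoxy)-4-(3-methylbut-2-enyl)-3-Ar-2-benzofuran-1(3H)-one
Conditions: MOMCl (1.5 equiv), i-Pr2NEt, CH2Cl2, 0 °C to rt
Reagents that add atoms: chloromethyl methyl ether, COCCl
Why: Base-mediated O-alkylation (MOM acetal formation) takes place at the only acidic hydroxyl, the hindered tertiary alcohol being inert at this temperature, and shields the phenol from activated DMSO in step 17.

Step 16
Reactants: 29 7-(methoxymethoxy)-4-(3-methylbut-2-enyl)-3-Ar-2-benzofuran-1(3H)-one
Product: 30 [2-(hydroxymethyl)-3-(methoxymethoxy)-6-(3-methylbut-2-enyl)phenyl](Ar)methanol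
Conditions: LiAlH4 (3 equiv), THF, 0 °C to rt; Na2SO4·10H2O
Reagents that add atoms: none
Why: Hydride reduction of the lactone to the 1,4-diol, the standard opening of 3-arylphthalides, leaves the MOM acetal, the aryl ethers and the isolated alkene untouched and keeps the carbinol carbon as the inconsequential epimer mixture.

Step 17
Reactants: 30 [2-(hydroxymethyl)-3-(methoxymethoxy)-6-(3-methylbut-2-enyl)phenyl](Ar)methanol
Product: 32 2-(Ar-carbonyl)-6-(methoxymethoxy)-3-(3-methylbut-2-enyl)benzaldehyde, via bis(alkoxysulfonium) salt 31 (not isolated)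
Conditions: (COCl)2 (5 equiv), DMSO (10 equiv), CH2Cl2, −78 °C; 30, −78 to −60 °C; Et3N (15 equiv), −78 to 0 °C
Reagents that add atoms: none
Why: Swern oxidation with excess reagent is chosen because both carbinols are turned into alkoxysulfonium ions before any carbonyl group exists, so that on addition of Et3N aldehyde and ketone appear together and the lactol path back to the phthalide is bypassed, while the tertiary alcohol cannot be oxidised.

Step 18
Reactants: 32 2-(Ar-carbonyl)-6-(methoxymethoxy)-3-(3-methylbut-2-enyl)benzaldehyde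
Product: 33 6-hydroxy-2-(Ar-carbonyl)-3-(3-methylbut-2-enyl)benzaldehyde (target, R)
Conditions: 2 M aq HCl, THF, 40 °C
Reagents that add atoms: none
Why: Acid-catalysed hydrolysis of the phenolic MOM acetal, assisted by the ortho formyl group, is run in acid rather than base because ortho-formyl benzophenones isomerise to phthalides with base, and it is mild enough for the tertiary alcohol, the prenyl group (no ortho hydroxyl to trap it) and the (R) centre.

**Compound list**
1 | 2-bromo-4-methylphenol | Cc1ccc(O)c(Br)c1 | starting material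
2 | 3-bromo-2-hydroxy-5-methylbenzaldehyde | Cc1cc(Br)c(O)c(C=O)c1 | intermediate
3 | 3-bromo-5-methyl-2-(prop-2-enyloxy)benzaldehyde | Cc1cc(Br)c(OCC=C)c(C=O)c1 | intermediate
4 | 3-bromo-5-methyl-2-(prop-2-enyloxy)phenyl formate | Cc1cc(Br)c(OCC=C)c(OC=O)c1 | intermediate
5 | 3-bromo-5-methyl-2-(prop-2-enyloxy)phenol | Cc1cc(O)c(OCC=C)c(Br)c1 | intermediate
6 | prenol (3-methylbut-2-en-1-ol) | CC(C)=CCO | starting material
7 | [(2S)-3,3-dimethyloxiran-2-yl]methanol | OC[C@@H]1OC1(C)C | intermediate
8 | [(2S)-3,3-dimethyloxiran-2-yl]methyl 4-methylbenzenesulfonate | Cc1ccc(cc1)S(=O)(=O)OC[C@@H]1OC1(C)C | intermediate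
9 | (2S)-2-{[3-bromo-5-methyl-2-(prop-2-enyloxy)phenoxy]methyl}-3,3-dimethyloxirane | Cc1cc(Br)c(OCC=C)c(OC[C@@H]2OC2(C)C)c1 | intermediate
10 | 2-bromo-6-{[(2S)-3,3-dimethyloxiran-2-yl]methoxy}-4-methylphenol | Cc1cc(Br)c(O)c(OC[C@@H]2OC2(C)C)c1 | intermediate
11 | 2-[(2R)-8-bromo-6-methyl-2,3-dihydro-1,4-benzodioxin-2-yl]propan-2-ol (Ar–Br) | Brc1cc(C)cc2c1O[C@@H](C(C)(C)O)CO2 | intermediate
12 | mucobromic acid (3,4-dibromo-5-hydroxyfuran-2(5H)-one) | OC1OC(=O)C(Br)=C1Br | starting material
13 | Ar–Li as its lithium alkoxide | [Li]c1cc(C)cc2c1O[C@@H](C(C)(C)O[Li])CO2 | intermediate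
14 | Ar–MgBr as its bromomagnesium alkoxide | Br[Mg]c1cc(C)cc2c1O[C@@H](C(C)(C)O[Mg]Br)CO2 | intermediate
15 | sodium (Z)-2,3-dibromo-4-oxobut-2-enoate | [Na+].[O-]C(=O)/C(Br)=C(Br)\C=O | intermediate
16 | (Z)-2,3-dibromo-4-hydroxy-4-Ar-but-2-enoic acid | OC(=O)/C(Br)=C(Br)\C(O)c1cc(C)cc2c1O[C@@H](C(C)(C)O)CO2 | intermediate
17 | 3,4-dibromo-5-Ar-furan-2(5H)-one (C5 epimers) | O=C1OC(c2cc(C)cc3c2O[C@@H](C(C)(C)O)CO3)C(Br)=C1Br | intermediate
18 | 2,3-dibromoprop-1-ene | C=C(Br)CBr | starting material
19 | 2-methylprop-1-enylmagnesium bromide | CC(C)=C[Mg]Br | starting material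
20 | 2-bromo-5-methylhexa-1,4-diene | C=C(Br)CC=C(C)C | intermediate
21 | (5-methylhexa-1,4-dien-2-yl)lithium | [Li]C(=C)CC=C(C)C | intermediate
22 | 4,4,5,5-tetramethyl-2-(5-methylhexa-1,4-dien-2-yl)-1,3,2-dioxaborolane | C=C(CC=C(C)C)B1OC(C)(C)C(C)(C)O1 | intermediate
23 | 3-bromo-4-(5-methylhexa-1,4-dien-2-yl)-5-Ar-furan-2(5H)-one | O=C1OC(c2cc(C)cc3c2O[C@@H](C(C)(C)O)CO3)C(C(=C)CC=C(C)C)=C1Br | intermediate
24 | tributyl(1-ethoxyethenyl)stannane | CCCC[Sn](CCCC)(CCCC)C(=C)OCC | starting material
25 | 3-(1-ethoxyethenyl)-4-(5-methylhexa-1,4-dien-2-yl)-5-Ar-furan-2(5H)-one | C=C(OCC)C1=C(C(=C)CC=C(C)C)C(c2cc(C)cc3c2O[C@@H](C(C)(C)O)CO3)OC1=O | intermediate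
26 | 7-ethoxy-4-(3-methylbut-2-enyl)-3-Ar-5,6-dihydro-2-benzofuran-1(3H)-one | CCOC1=C2C(=O)OC(c3cc(C)cc4c3O[C@@H](C(C)(C)O)CO4)C2=C(CC=C(C)C)CC1 | intermediate
27 | 7-hydroxy-4-(3-methylbut-2-enyl)-3-Ar-5,6-dihydro-2-benzofuran-1(3H)-one (enol form) | OC1=C2C(=O)OC(c3cc(C)cc4c3O[C@@H](C(C)(C)O)CO4)C2=C(CC=C(C)C)CC1 | intermediate
28 | 7-hydroxy-4-(3-methylbut-2-enyl)-3-Ar-2-benzofuran-1(3H)-one | O=C1OC(c2cc(C)cc3c2O[C@@H](C(C)(C)O)CO3)c2c1c(O)ccc2CC=C(C)C | intermediate
29 | 7-(methoxymethoxy)-4-(3-methylbut-2-enyl)-3-Ar-2-benzofuran-1(3H)-one | O=C1OC(c2cc(C)cc3c2O[C@@H](C(C)(C)O)CO3)c2c1c(OCOC)ccc2CC=C(C)C | intermediate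
30 | [2-(hydroxymethyl)-3-(methoxymethoxy)-6-(3-methylbut-2-enyl)phenyl](Ar)methanol | OCc1c(OCOC)ccc(CC=C(C)C)c1C(O)c1cc(C)cc2c1O[C@@H](C(C)(C)O)CO2 | intermediate
31 | bis(dimethylsulfonio) ether of 30, dichloride | C[S+](C)OCc1c(OCOC)ccc(CC=C(C)C)c1C(O[S+](C)C)c1cc(C)cc2c1O[C@@H](C(C)(C)O)CO2.[Cl-].[Cl-] | intermediate
32 | 2-(Ar-carbonyl)-6-(methoxymethoxy)-3-(3-methylbut-2-enyl)benzaldehyde | O=Cc1c(OCOC)ccc(CC=C(C)C)c1C(=O)c1cc(C)cc2c1O[C@@H](C(C)(C)O)CO2 | intermediate
33 | 6-hydroxy-2-(Ar-carbonyl)-3-(3-methylbut-2-enyl)benzaldehyde (CNP0373866.1) | CC(C)=CCc1ccc(O)c(C=O)c1C(=O)c1cc(C)cc2c1O[C@@H](C(C)(C)O)CO2 | target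

**Step count.** Total: 18 steps. Longest linear sequence: 15 steps (steps 1–3, 5–7 and 10–18).

**Steps most likely to fail**

1. **Step 12.** The closure may be too slow. The five-membered ring spreads the two arms apart, and the arm at butenolide C4 must turn its prenyl-bearing side toward the C5 aryl group. Diels–Alder oligomerisation of the dienes and loss of the enol ether could then overtake ring closure.
 - The fallback makes the same bond by a polar closure instead of a pericyclic one, and sets out from 25.
 - Brief treatment with oxalic acid in wet THF at 0 °C hydrolyses the simple enol ether to the 3-acetylbutenolide F1.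
 - Condensation with pyrrolidine (PhMe, 4 Å MS, catalytic AcOH, rt to 60 °C) gives the 2-aminotriene F2. Its much stronger donor lets the enamine CH2 add to the terminal CH2 of the lactone-conjugated diene, as an intramolecular vinylogous Stork-type Michael addition.
 - The resulting vinylogous carbamate F3 is hydrolysed with 1 M HCl in THF, and the route is rejoined at 27.

2. **Step 7.** Bromine–magnesium exchange or conjugate addition–elimination on the dibromoalkene may compete with carbonyl addition, and the carboxylate salt may dissolve poorly at low temperature.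
 - The fallback reverses the polarity and introduces the halogens last, setting out from 11.
 - n-BuLi (2.1 equiv) followed by DMF gives the aldehyde F4.
 - LiC≡CCO2Et (from ethyl propiolate and LiN(iPr)2, THF, −78 °C) adds to it to give the hydroxy ynoate F5.
 - Syn-distannylation with (Bu3Sn)2 and Pd(PPh3)4 in THF at reflux places ester and carbinol cis, so that lactonisation follows and gives the 3,4-bis(tributylstannyl)butenolide F6.
 - Br2 (2 equiv) in CH2Cl2 at −78 °C, where tin–bromine exchange outruns ring bromination, then rejoins the route at 17.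

3. **Step 17.** Activation of the hindered diaryl carbinol may be incomplete. The hydroxy aldehyde would then close to a lactol and be over-oxidised back to the lactone level. The activated carbinol might also ionise and close to a cyclic ether.
 - The fallback oxidises stepwise, with the phenol and the primary alcohol tied together, and sets out from 28.
 - LiAlH4 in THF gives the phenolic diol F7.
 - 2,2-Dimethoxypropane with PPTS ties the phenol and the CH2OH group into the six-membered acetonide F8.
 - Dess–Martin periodinane oxidises the only remaining oxidisable carbinol to the ketone F9.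
 - 80% AcOH at 40 °C releases the salicyl alcohol F10.
 - Activated MnO2 in CH2Cl2 oxidises its benzylic CH2OH. The only cyclic form here is a hemiketal that cannot be oxidised further, so the route is rejoined directly at 33 and steps 15–18 are replaced.

**Further compounds**
F1 | step 12 | 3-acetyl-4-(5-methylhexa-1,4-dien-2-yl)-5-Ar-furan-2(5H)-one | CC(=O)C1=C(C(=C)CC=C(C)C)C(c2cc(C)cc3c2O[C@@H](C(C)(C)O)CO3)OC1=O
F2 | step 12 | 4-(5-methylhexa-1,4-dien-2-yl)-3-[1-(pyrrolidin-1-yl)ethenyl]-5-Ar-furan-2(5H)-one | C=C(N1CCCC1)C1=C(C(=C)CC=C(C)C)C(c2cc(C)cc3c2O[C@@H](C(C)(C)O)CO3)OC1=O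
F3 | step 12 | 4-(3-methylbut-2-enyl)-7-(pyrrolidin-1-yl)-3-Ar-5,6-dihydro-2-benzofuran-1(3H)-one | O=C1OC(c2cc(C)cc3c2O[C@@H](C(C)(C)O)CO3)C2=C(CC=C(C)C)CCC(N3CCCC3)=C12
F4 | step 7 | (3R)-3-(2-hydroxypropan-2-yl)-7-methyl-2,3-dihydro-1,4-benzodioxine-5-carbaldehyde | O=Cc1cc(C)cc2c1O[C@@H](C(C)(C)O)CO2
F5 | step 7 | ethyl 4-hydroxy-4-Ar-but-2-ynoate | CCOC(=O)C#CC(O)c1cc(C)cc2c1O[C@@H](C(C)(C)O)CO2
F6 | step 7 | 3,4-bis(tributylstannyl)-5-Ar-furan-2(5H)-one | CCCC[Sn](CCCC)(CCCC)C1=C([Sn](CCCC)(CCCC)CCCC)C(c2cc(C)cc3c2O[C@@H](C(C)(C)O)CO3)OC1=O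
F7 | step 17 | 2-(hydroxymethyl)-3-[hydroxy(Ar)methyl]-4-(3-methylbut-2-enyl)phenol | OCc1c(O)ccc(CC=C(C)C)c1C(O)c1cc(C)cc2c1O[C@@H](C(C)(C)O)CO2
F8 | step 17 | [2,2-dimethyl-6-(3-methylbut-2-enyl)-4H-1,3-benzodioxin-5-yl](Ar)methanol | CC1(C)OCc2c(O1)ccc(CC=C(C)C)c2C(O)c1cc(C)cc2c1O[C@@H](C(C)(C)O)CO2
F9 | step 17 | [2,2-dimethyl-6-(3-methylbut-2-enyl)-4H-1,3-benzodioxin-5-yl](Ar)methanone | CC1(C)OCc2c(O1)ccc(CC=C(C)C)c2C(=O)c1cc(C)cc2c1O[C@@H](C(C)(C)O)CO2
F10 | step 17 | [3-hydroxy-2-(hydroxymethyl)-6-(3-methylbut-2-enyl)phenyl](Ar)methanone | OCc1c(O)ccc(CC=C(C)C)c1C(=O)c1cc(C)cc2c1O[C@@H](C(C)(C)O)CO2
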